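Turn each charge of J into a time before you trust your hunch that [D] at the end grows in step with the charge. These are the flasks and readings you sent:

| flask | J | remark | time |
|---|---|---|---|
| Thursday's | 0.0065 M | run made earlier |  |
| Wednesday's | 0.017 M | run made earlier |  |
| Saturday's | 0.060 M | run made earlier |  |
| dawn | 0.0060 M |  | 50 min |
| autumn | 0.012 M |  | 50 min |
| summer | 0.025 M |  | 50 min |
| dusk | 0.050 M |  | 50 min |

| run | time / min | D / % | J / % |
|---|---|---|---|
| Thursday's | 4.00 | 3 | 75 |
| Thursday's | 8.00 | 7 | 45 |
| Thursday's | 15.0 | 19 | 6 |
| Thursday's | 25.0 | 23 | 0 |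
| Thursday's | 50.0 | 25 | 0 |
| Wednesday's | 4.00 | 0 | 91 |
| Wednesday's | 8.00 | 2 | 78 |
| Wednesday's | 15.0 | 8 | 58 |
| Wednesday's | 25.0 | 15 | 43 |
| Wednesday's | 50.0 | 23 | 3 |
| Saturday's | 4.00 | 1 | 101 |
| Saturday's | 8.00 | 2 | 94 |
| Saturday's | 15.0 | 3 | 89 |
| Saturday's | 25.0 | 4 | 83 |
| Saturday's | 50.0 | 7 | 68 |

(scatter of a reading: 2 percentage points)

- solid, in amounts per volume of the solution: J
- at the start none of J is in solution
- a step back or a flat step of under half a percent of the largest counts as no turn
- "hardly changes" means that all values lie within two and a half points (for a concentration: within two and a half percent of the largest)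
- a step back or a flat step of under half a percent of the largest counts as no turn

- [D] at the end for dawn, autumn, summer, dusk, in this order
- how that number moves from the first to the last of them (falls, then rises / rises all the way / falls all the way / hardly changes / rises, then falls)

In molar terms, the runs lose J at nearly the same pace despite their different charges. Saturday's flask loses 0.0192 M of J in 50.0 min, and I call that loss per minute the clearing pace, 3.84 × 10⁻⁴ M min⁻¹. Wednesday's flask reads 3.88 × 10⁻⁴ M min⁻¹ up to 25.0 min. A pace that doesn't follow the charge reads as zero order in J, with the going into solution as the rate-limiting step.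

The charge divided by this pace is the time a flask needs to clear its J. Dawn needs 15.6 min and autumn 31.3 min, which is less than 50 min, so I expect both to use up their charge. Summer needs 65.1 min and dusk 130 min, which is more than 50 min, so I expect each to lose the same 0.0192 M.

For the yield, Thursday's flask has J at 0 % by 25.0 min and ends with D at 25 % of its charge, while Saturday's flask reads D at 21.9 % of the J it has lost. Taking Thursday's share, I reckon 0.00150 M for dawn, 0.00300 M for autumn, and 0.00480 M for both summer and dusk. Your hunch therefore holds from dawn to autumn. The row still climbs from autumn to summer, though by less than the charge does, and it stays level from summer to dusk, the two flasks I expect to keep some J; since a flat step counts as no turn, it reads as a rise from first to last.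

The forecast gives 0.0015 M, 0.003 M, 0.0045 M and 0.0045 M, shape rises all the way, a little under my figure for the last two, and its ground is this: “J is consumed at a zero-order, dissolution-limited rate”.

The flasks give 0.00154 M, 0.00301 M, 0.00465 M and 0.00465 M, and the row rises all the way.

    E ⇌ D (K = 11.6, k = 0.0827 min⁻¹)
    L ⇌ E (k = 0.0100 min⁻¹)
    J ⇌ E, rate k3*(cs3 - [E]) while solid is left; crystals form when [E] > cs3 (solubility = 20.0 mM, k = 0.0215 min⁻¹)
    D ⇌ L (K = 2.46, k = 0.0105 min⁻¹)

In dawn's flask at 50.0 min, more of the charge stands as the other product L, 71.9 %, than as D, 25.6 %. The clearing pace of 3.84 × 10⁻⁴ M min⁻¹ takes summer's J down to 23.2 % at 50.0 min, and summer's flask holds 19.3 %. The same pace takes dusk's J down to 61.6 %, and dusk's flask holds 59.7 % at 50.0 min.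

The earlier runs and the new flask come from a simulation for substances that don't exist, and the scatter is random.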